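The excess of the product is the easy reading, so it comes first.

common to all: left-handed substrate 0.16 M; right-handed substrate 0.16 M; free catalyst 14 mM; added ligand 31 mM
- delta: coupling partner 0.20 M; racemization catalyst 4 mM; run made earlier
- zeta: coupling partner 0.80 M; racemization catalyst 4 mM; run made earlier
- flask: coupling partner 0.400 M; racemization catalyst 4.0 mM; time 40 h

| run | time / h | left-handed product / % | right-handed product / % |
|---|---|---|---|
| delta | 2.50 | 12.5 | 2.9 |
| delta | 4.00 | 14.1 | 3.8 |
| delta | 8.00 | 15.8 | 4.4 |
| delta | 12.0 | 15.0 | 4.7 |
| delta | 20.0 | 15.1 | 3.8 |
| delta | 30.0 | 15.3 | 4.0 |
| zeta | 5.00 | 46.5 | 12.3 |
| zeta | 10.0 | 48.0 | 13.0 |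
| zeta | 15.0 | 47.9 | 12.6 |
| zeta | 20.0 | 48.4 | 12.5 |
| zeta | 25.0 | 48.5 | 12.9 |
| zeta | 30.0 | 48.5 | 13.0 |

(readings scatter by 0.3 percentage points)
- free catalyst is single-handed; left-handed substrate and right-handed substrate are mirror images of each other, charged as a racemate, each of them at the stated concentration
- the earlier runs were read with a standard deviation of 0.3 percentage points
- an excess is the difference of the two amounts in percent of their sum
- an excess is below zero if the other one leads
* left-handed product and right-handed product together, in percent of the left-handed substrate and right-handed substrate charged together, at 40 h
* excess of left-handed product over right-handed product in the product at 40 h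
* whether the exchange between left-handed substrate and right-handed substrate keeps pace with the reaction: how far the product's excess at 40 h gets from its value without exchange to its value with instant exchange (above 80% keeps pace, below 20% hardly takes part, else lags behind)

Does the excess fall as the reaction proceeds? Over its last three readings, delta gives a yield of 19.3% with excess 56.8%. Zeta gives 61.3% with 58.2%. The excess is no lower in zeta, so this reckoning takes the two substrates as staying equal: exchange keeps pace, and the excess stays near these values.

Why does product stop while substrate remains? Delta's product equals 30.9% of its coupling partner, and zeta's 24.5%. This reckoning therefore assumes that the partner decomposes in a first-order side reaction. Coupling is also taken as first order in partner, so the partner's concentration cancels from the ratio of the two paths.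

Let Sc be the substrate pair charged, S what is left, Bc the partner charged and P the product. With the catalyst charges held as in these runs, G = ln(Sc/S)/(Bc − P) at the product's plateau should stay constant. Delta gives 1.55 /M and zeta 1.57 /M. Their mean 1.56 /M is the competition constant: logarithmic substrate loss per molar of partner decomposed.

What does G give here? Solving that equation for this flask by repeated substitution gives a yield of 35.8%.

The forecast gives 36% (33% to 39%), excess 58% (56% to 60%), and "keeps pace". It parts from this reckoning on the stop: “That points to the coupling catalyst dying”.

The flask gives 36.0%, excess 58.6%, and "keeps pace", at 99.4% of the way.

    coupling partner + free catalyst + left-handed substrate → free catalyst + left-handed product (k = 3.30 /M²/min)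
    coupling partner + free catalyst + right-handed substrate → free catalyst + right-handed product (k = 0.860 /M²/min)
    left-handed substrate + racemization catalyst ⇌ right-handed substrate + racemization catalyst, rate k3*[racemization catalyst]*[left-handed substrate] forward; the back reaction follows from the equilibrium constant (k = 220 /M/min)
    free catalyst + added ligand ⇌ idle complex, settled at all times (K = 72.0 /M)
    coupling partner → decomposed reagent (k = 0.00710 /min)

In the flask at 1.18 h, the left-handed coupling step gives the coupling partner a half-life of 5.1 h, while decomposition gives a shorter one of 1.63 h. The partner, the limiting reagent, stands at 0% after 20.0 h, while free catalyst holds 38.3% at 4.00 h and 38.3% at 40.0 h. This flask's result returns G as 1.57 /M. For a neighbouring flask with 1.6 M of partner, G from the earlier runs gives 87.2%; that flask gives 87.4%.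

The readings were computed on assumed constants, and the scatter is random.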